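**Plan**
- Retrosynthesis: the C7–allyl bond is cut first (aromatic Claisen, back to the 6‑O‑allyl ether 17). The C2–aryl and C3–CH3 bonds are then cut together, back to the 2,3‑unsubstituted benzofuran 10, aryl boronic ester 11 and MeOTf 12. Finally O1–C2 and C3–C3a are cut, back to o‑iodophenol 6 and trimethylsilylacetylene, and 6 is traced to isovanillin.
- Enabling feature: the tetrasubstituted C2=C3 enol‑ether bond of the furan ring (O1–C2(aryl)=C3(CH3)–C3a). A C2 boronate ate complex of the bare benzofuran is nucleophilic at C3 and can hand its boron‑bound aryl group to C2.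
- Forward: the benzene ring comes from isovanillin (O‑allylation, Baeyer–Villiger, iodination). The furan ring is closed by Sonogashira coupling and 5‑endo‑dig cyclisation. C3–CH3 and C2–aryl are installed in one flask, oxidation/dehydration re‑aromatises the furan, and a Claisen shift moves the allyl group from O6 to C7.
- The allyl group stays on oxygen until the end, so it protects the phenol during the organolithium step and no separate protecting group is needed.
- Stereochemistry: the target has none. The two centres created in the key step (trans, racemic) are erased on re‑aromatisation.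

Key step: step 6

Remark: the target SMILES contains no stereocentre and no stereogenic double bond, so it is one achiral compound and no absolute stereocontrol is required.

**Route**

Step 1
Reactants: 1 isovanillin; 2 allyl bromide
Product: 3 3-(allyloxy)-4-methoxybenzaldehyde
Conditions: K2CO3, DMF, rt
Reagents that add atoms: none
Why: Williamson ether synthesis (SN2) of the only acidic OH of 1 with a reactive allylic bromide, the aldehyde being inert to carbonate in DMF.

Step 2
Reactants: 3 3-(allyloxy)-4-methoxybenzaldehyde
Product: 5 3-(allyloxy)-4-methoxyphenol, via aryl formate 4 (not isolated)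
Conditions: mCPBA, CH2Cl2, 0 °C to rt; aq. NaHCO3 wash; then K2CO3 (cat.), MeOH, rt
Reagents that add atoms: mCPBA, O=C(OO)c1cccc(Cl)c1
Why: Baeyer–Villiger oxidation of an electron‑rich aryl aldehyde (Dakin‑type), in which the aryl group bearing a para‑methoxy group migrates in preference to hydride to give formate 4, which is methanolysed directly, while the monosubstituted, inductively deactivated allyl ether alkene should be epoxidised far more slowly than the aldehyde is consumed.

Step 3
Reactants: 5 3-(allyloxy)-4-methoxyphenol
Product: 6 5-(allyloxy)-2-iodo-4-methoxyphenol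
Conditions: NIS (1.0 equiv), MeCN, −10 to 0 °C, dark
Reagents that add atoms: N-iodosuccinimide, O=C1CCC(=O)N1I
Why: electrophilic aromatic iodination at the carbon ortho to the free OH and para to the allyloxy group, which is the most activated and least hindered site (the carbon between the two oxygens is shielded), and the alkene sits on a meta ether chain that cannot reach the phenol oxygen for iodo‑etherification.

Step 4
Reactants: 6 5-(allyloxy)-2-iodo-4-methoxyphenol; 7 trimethylsilylacetylene
Product: 8 5-(allyloxy)-4-methoxy-2-[(trimethylsilyl)ethynyl]phenol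
Conditions: PdCl2(PPh3)2 (cat.), CuI (cat.), Et3N, THF, rt
Reagents that add atoms: none
Why: Sonogashira coupling of an aryl iodide, which undergoes oxidative addition at room temperature, with a silyl‑capped alkyne that can couple only once; free o‑iodophenols and allyl aryl ethers are tolerated under these mild amine/copper conditions.

Step 5
Reactants: 8 5-(allyloxy)-4-methoxy-2-[(trimethylsilyl)ethynyl]phenol
Product: 10 6-(allyloxy)-5-methoxybenzofuran, via ethynylphenol 9 (not isolated)
Conditions: TBAF (1 M in THF, 1.2 equiv), THF, 65 °C
Reagents that add atoms: none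
Why: fluoride‑induced protodesilylation gives terminal alkyne 9, whose phenoxide adds to the triple bond in a 5‑endo‑dig hydroalkoxylation (fluoride‑promoted cyclisation of o‑alkynylphenols), and protonation of the vinyl anion gives the aromatic furan ring.

Step 6
Reactants: 10 6-(allyloxy)-5-methoxybenzofuran; 11 3,4,5-trimethoxyphenylboronic acid pinacol ester; 12 methyl trifluoromethanesulfonate
Product: 15 rac-(2S,3S)-2-[6-(allyloxy)-5-methoxy-3-methyl-2-(3,4,5-trimethoxyphenyl)-2,3-dihydrobenzofuran-2-yl]-4,4,5,5-tetramethyl-1,3,2-dioxaborolane (aryl trans to the C3 methyl, boron cis to it), via 2-lithiobenzofuran 13 (not isolated), via borate complex 14 (not isolated)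
Conditions: n-BuLi (1.05 equiv), THF, −78 °C; 11, −78 to 0 °C; MeOTf (1.5 equiv), −78 °C to rt
Reagents that add atoms: none
Why: Proposed new method: n-BuLi removes the kinetically most acidic C2–H of 10, the 2‑lithio species 13 adds to the boron of 11, and in ate complex 14 the anionic boron raises the energy of the C2=C3 enol‑ether π bond so that C3 attacks methyl triflate while the trimethoxyphenyl group shifts from boron to the developing oxocarbenium carbon C2 (electrophile‑induced 1,2‑metallate rearrangement). The closest known reaction types are the alkylative 1,2‑migration of indol‑2‑yl borates triggered by carbon electrophiles and the Zweifel‑type halogen‑induced arylation of furan‑2‑yl and benzofuran‑2‑yl boronate complexes; new here is the combination of a benzofuran‑2‑yl pinacol boronate, an aryl migrating group and an alkyl triflate. No ring is closed: the furan ring is only dearomatised, which is cheap because the benzene sextet stays intact. The two new stereocentres C2 and C3 are set together by the anti‑periplanar course of the shift, so that aryl and methyl end up trans (boron cis to methyl) in racemic form, and both are erased again in step 7. The step needs lithiation at C2 instead of at the allyl ether or at C7–H between the two oxygens, and C‑methylation at C3 instead of O‑methylation of the pinacolate; this is secured by the much higher kinetic acidity of the furan α‑hydrogen at −78 °C, by the absence of a doubly activated benzylic–allylic CH2 (the allyl group is still on oxygen at this stage) and by the soft, borate‑activated character of C3. Only the aryl group can migrate, because the pinacolate oxygens are non‑migrating ligands.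

Step 7
Reactants: 15 the C2 boronate from step 6
Product: 17 6-(allyloxy)-5-methoxy-3-methyl-2-(3,4,5-trimethoxyphenyl)benzofuran, via hemiketal 16 (not isolated)
Conditions: NaBO3·4H2O, THF/H2O (1:1), rt; aq. Na2S2O3, extraction; crude 16, TsOH·H2O (cat.), toluene, 60 °C
Reagents that add atoms: none
Why: perborate oxidation of the C–B bond (boron‑to‑oxygen 1,2‑shift, as in a hydroboration–oxidation work‑up) gives hemiketal 16, the ring tautomer of an o‑hydroxybenzyl aryl ketone, and the acid‑catalysed cyclodehydration of such ketones to 2‑arylbenzofurans is classical and driven by aromatisation; both transient stereocentres vanish and the oxygen brought in by the oxidant leaves again as water.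

Step 8
Reactants: 17 6-(allyloxy)-5-methoxy-3-methyl-2-(3,4,5-trimethoxyphenyl)benzofuran
Product: 18 7-allyl-5-methoxy-3-methyl-2-(3,4,5-trimethoxyphenyl)benzofuran-6-ol (target)
Conditions: PhNEt2, 200 °C, sealed tube, Ar
Reagents that add atoms: none
Why: aromatic Claisen rearrangement ([3,3]‑sigmatropic shift, then tautomerisation to the phenol), in which C5 is blocked by OMe and the para position is the ring‑fusion carbon, so the allyl group can only arrive at C7, across the C6–C7 bond that has the higher double‑bond character in a benzofuran.

**Compound list**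
1 | isovanillin (3-hydroxy-4-methoxybenzaldehyde) | O=Cc1ccc(OC)c(O)c1 | starting material
2 | allyl bromide | C=CCBr | starting material
3 | 3-(allyloxy)-4-methoxybenzaldehyde | C=CCOc1cc(C=O)ccc1OC | intermediate
4 | 3-(allyloxy)-4-methoxyphenyl formate | C=CCOc1cc(OC=O)ccc1OC | intermediate
5 | 3-(allyloxy)-4-methoxyphenol | C=CCOc1cc(O)ccc1OC | intermediate
6 | 5-(allyloxy)-2-iodo-4-methoxyphenol | C=CCOc1cc(O)c(I)cc1OC | intermediate
7 | trimethylsilylacetylene | C[Si](C)(C)C#C | starting material
8 | 5-(allyloxy)-4-methoxy-2-[(trimethylsilyl)ethynyl]phenol | C=CCOc1cc(O)c(C#C[Si](C)(C)C)cc1OC | intermediate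
9 | 5-(allyloxy)-2-ethynyl-4-methoxyphenol | C=CCOc1cc(O)c(C#C)cc1OC | intermediate
10 | 6-(allyloxy)-5-methoxybenzofuran | C=CCOc1cc2occc2cc1OC | intermediate
11 | 3,4,5-trimethoxyphenylboronic acid pinacol ester | COc1cc(B2OC(C)(C)C(C)(C)O2)cc(OC)c1OC | starting material
12 | methyl trifluoromethanesulfonate | COS(=O)(=O)C(F)(F)F | starting material
13 | [6-(allyloxy)-5-methoxybenzofuran-2-yl]lithium | [Li]c1cc2cc(OC)c(OCC=C)cc2o1 | intermediate
14 | lithium [6-(allyloxy)-5-methoxybenzofuran-2-yl](pinacolato)(3,4,5-trimethoxyphenyl)borate | [Li+].C=CCOc1cc2oc(cc2cc1OC)[B-]1(OC(C)(C)C(C)(C)O1)c1cc(OC)c(OC)c(OC)c1 | intermediate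
15 | rac-(2S,3S)-2-[6-(allyloxy)-5-methoxy-3-methyl-2-(3,4,5-trimethoxyphenyl)-2,3-dihydrobenzofuran-2-yl]-4,4,5,5-tetramethyl-1,3,2-dioxaborolane (aryl trans to methyl; racemate, one enantiomer drawn) | c1c(OCC=C)c(OC)cc2c1O[C@](B1OC(C)(C)C(C)(C)O1)(c1cc(OC)c(OC)c(OC)c1)[C@H]2C | intermediate
16 | 6-(allyloxy)-5-methoxy-3-methyl-2-(3,4,5-trimethoxyphenyl)-2,3-dihydrobenzofuran-2-ol (racemic mixture of diastereomers in ring–chain equilibrium with the o-hydroxyaryl ketone; configuration not defined) | C=CCOc1cc2OC(O)(c3cc(OC)c(OC)c(OC)c3)C(C)c2cc1OC | intermediate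
17 | 6-(allyloxy)-5-methoxy-3-methyl-2-(3,4,5-trimethoxyphenyl)benzofuran | C=CCOc1cc2oc(-c3cc(OC)c(OC)c(OC)c3)c(C)c2cc1OC | intermediate
18 | 7-allyl-5-methoxy-3-methyl-2-(3,4,5-trimethoxyphenyl)benzofuran-6-ol (CNP0110777.0, achiral) | C=CCc1c(O)c(OC)cc2c(C)c(-c3cc(OC)c(OC)c(OC)c3)oc12 | target

**Step count and risks**

Total step count: 8. Longest linear sequence: 8 steps, from isovanillin 1 to 18; compounds 2, 7, 11 and 12 are purchased.

Steps most likely to fail:

1. Step 6 (proposed new method). The hard methylating agent may alkylate a pinacolate oxygen, or C3 may not engage, so that the ate complex reverts to 10 and 11 on work‑up; deprotonation may also stray to the allyl ether. The fallback uses known chemistry only, sets out from 10 and returns at 17. Benzofuran 10 is lithiated at C2 as before (13) and transmetallated with ZnCl2 to [6-(allyloxy)-5-methoxybenzofuran-2-yl]zinc chloride F1. Negishi coupling with 5-bromo-1,2,3-trimethoxybenzene (Pd(PPh3)4 cat., THF, 50 °C) should give 6-(allyloxy)-5-methoxy-2-(3,4,5-trimethoxyphenyl)benzofuran F2. NBS in DMF at 0 °C should brominate C3, the most nucleophilic carbon of a 2‑arylbenzofuran, to give 6-(allyloxy)-3-bromo-5-methoxy-2-(3,4,5-trimethoxyphenyl)benzofuran F3. Bromine–lithium exchange (n-BuLi, THF, −78 °C) to [6-(allyloxy)-5-methoxy-2-(3,4,5-trimethoxyphenyl)benzofuran-3-yl]lithium F4 and immediate quench with iodomethane at −78 °C should give 17.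

2. Step 7. Oxidative cleavage of the congested tertiary C–B bond may be sluggish, or the electron‑rich ring‑opened phenol ketone may be over‑oxidised under the basic peroxide conditions. The fallback sets out from 15 and returns at 17 without an oxidant acting on boron. Protodeboronation of the tertiary benzylic boronate (TBAF·3H2O, toluene, 45 °C) should give rac-(2S,3S)-6-(allyloxy)-5-methoxy-3-methyl-2-(3,4,5-trimethoxyphenyl)-2,3-dihydrobenzofuran F5 (trans; the cis epimer would serve equally). Dehydrogenation with DDQ (dioxane, 80 °C), the standard conversion of 2‑aryl‑3‑methyl‑2,3‑dihydrobenzofurans into benzofurans, should then give 17.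

3. Step 3. Site selectivity may be lost (iodination at the carbon between the two oxygens), the alkene may be attacked, or the p‑alkoxyphenol may be oxidised towards a quinone. The fallback sets out from 5, returns at 10 and bypasses steps 3–5 by building the furan ring without halogenation. Phenol 5 is O‑alkylated with bromoacetaldehyde diethyl acetal (K2CO3, DMF, 100 °C) to 2-(allyloxy)-4-(2,2-diethoxyethoxy)-1-methoxybenzene F6. Acid‑mediated cyclodehydration (Amberlyst‑15, chlorobenzene, 120 °C) should close onto the ring carbon para to the allyloxy group and give 10.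

**Further compounds**
F1 | step 6 | [6-(allyloxy)-5-methoxybenzofuran-2-yl]zinc chloride | Cl[Zn]c1cc2cc(OC)c(OCC=C)cc2o1
F2 | step 6 | 6-(allyloxy)-5-methoxy-2-(3,4,5-trimethoxyphenyl)benzofuran | C=CCOc1cc2oc(-c3cc(OC)c(OC)c(OC)c3)cc2cc1OC
F3 | step 6 | 6-(allyloxy)-3-bromo-5-methoxy-2-(3,4,5-trimethoxyphenyl)benzofuran | C=CCOc1cc2oc(-c3cc(OC)c(OC)c(OC)c3)c(Br)c2cc1OC
F4 | step 6 | [6-(allyloxy)-5-methoxy-2-(3,4,5-trimethoxyphenyl)benzofuran-3-yl]lithium | C=CCOc1cc2oc(-c3cc(OC)c(OC)c(OC)c3)c([Li])c2cc1OC
F5 | step 7 | rac-(2S,3S)-6-(allyloxy)-5-methoxy-3-methyl-2-(3,4,5-trimethoxyphenyl)-2,3-dihydrobenzofuran (trans, one enantiomer drawn) | c1c(OCC=C)c(OC)cc2c1O[C@H](c1cc(OC)c(OC)c(OC)c1)[C@H]2C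
F6 | step 3 | 2-(allyloxy)-4-(2,2-diethoxyethoxy)-1-methoxybenzene | C=CCOc1cc(OCC(OCC)OCC)ccc1OC
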